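**Plan**

1. Retrosynthesis cuts, in this order: the aryl–vinyl bond at C4 of dihydrobenzofuran 1 (Suzuki coupling with a Z-alkenylboronate); the six O–CH3 bonds; the bond from C3 of dihydrobenzofuran 1 to C5' of dihydrobenzofuran 2 (decarboxylative nickel arylation); the C3'–aryl bond of fragment 2 (same reaction); and in each dihydrobenzofuran the C2–C3 bond (rhodium carbene C–H insertion into a 4-methoxybenzyl ether).
2. Forward, each five-membered oxygen ring arises by insertion of an aryldiazoacetate carbene into its ortho O–CH2Ar group, which leaves a carboxyl group exactly on C3 (C3'). That carboxyl is then spent as CO2: first to attach the 3,5-dimethoxyphenyl ring of fragment 2, then to join the two fragments. Demethylation and the cis-styryl group come last.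
3. Enabling feature: C3 of ring system 1 is a benzylic ring carbon next to the aryl-bearing C2, so its planar radical is shielded on one face. C5' is the only aromatic C–H of fragment 2 with two hydrogen neighbours (the 5-position of a 1,2,3-trisubstituted benzo ring), so iridium borylation marks exactly that carbon.
4. Stereochemistry: C2 (S) and C2' (R) come from catalyst control in the two C–H insertions (antipodal Rh2(PTTL)4 catalysts). C3 (S) and C3' (R) come from substrate control in the two radical arylations (aryl enters trans to the C2 aryl). The Z alkene comes from a Z-alkenylboronate coupled with retention.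

Key step: step 14

Remarks before the steps:
- Benzofuran numbering is used, unprimed for the dihydrobenzofuran that carries the styryl group (ring system 1, from fragment 1) and primed for the other (ring system 2, fragment 2).
- Assumption on the sense of induction: Rh2(S-PTTL)4 (dirhodium tetrakis[N-phthaloyl-(S)-tert-leucinate]) is taken to give the 2R cis esters in this aryldiazoacetate C–H insertion. Hence the R catalyst is used for ring system 1 and the S catalyst for ring system 2; if the sense were opposite, the two catalysts are exchanged.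
- Compounds 10, 16 (as a THF solution) and 22 are taken as purchasable.

**Fragment 1 (steps 1–5)**

Step 1
Reactants: 1 1-chloro-3,5-dimethoxybenzene
Product: 3 methyl 2-(2-chloro-6-hydroxy-4-methoxyphenyl)-2-oxoacetate, via dimethoxy ketoester 2 (not isolated)
Conditions: ClC(O)CO2Me, AlCl3, CH2Cl2, 0 °C; then BCl3, 0 °C to rt; aq. HCl
Reagents that add atoms: methyl chlorooxoacetate, COC(=O)C(Cl)=O
Why: Friedel–Crafts acylation of the electron-rich arene should go ortho to chlorine (para to one methoxy group and ortho to the other, the site between the two methoxy groups being more hindered), and BCl3 then cleaves only the methyl ether that can chelate to the new ketone carbonyl (chelation-controlled ortho-demethylation).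

Step 2
Reactants: 3 methyl 2-(2-chloro-6-hydroxy-4-methoxyphenyl)-2-oxoacetate; 4 4-methoxybenzyl chloride
Product: 5 methyl 2-{2-chloro-4-methoxy-6-[(4-methoxyphenyl)methoxy]phenyl}-2-oxoacetate
Conditions: K2CO3, Bu4NI (cat.), DMF, 50 °C
Reagents that add atoms: none
Why: Williamson etherification of the only phenol installs the CH2 group that becomes C2 together with its 4-methoxyphenyl substituent.

Step 3
Reactants: 5 methyl 2-{2-chloro-4-methoxy-6-[(4-methoxyphenyl)methoxy]phenyl}-2-oxoacetate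
Product: 7 methyl 2-{2-chloro-4-methoxy-6-[(4-methoxyphenyl)methoxy]phenyl}-2-diazoacetate, via tosylhydrazone 6 (not isolated)
Conditions: TsNHNH2, MeOH, 50 °C; then DBU, CH2Cl2, 0 °C to rt
Reagents that add atoms: 4-methylbenzenesulfonohydrazide, Cc1ccc(cc1)S(=O)(=O)NN
Why: Condensation at the activated ketone of the α-ketoester and base-induced loss of sulfinate (Bamford–Stevens route) should give the donor/acceptor aryldiazoacetate.

Step 4
Reactants: 7 methyl 2-{2-chloro-4-methoxy-6-[(4-methoxyphenyl)methoxy]phenyl}-2-diazoacetate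
Product: 8 methyl (2S,3R)-4-chloro-6-methoxy-2-(4-methoxyphenyl)-2,3-dihydro-1-benzofuran-3-carboxylate (2,3-cis)
Conditions: Rh2(R-PTTL)4 (1 mol %), toluene, −60 °C
Reagents that add atoms: none
Why: The rhodium donor/acceptor carbene should insert into the activated ortho benzylic ether C–H bond (intramolecular 1,5 C–H insertion), closing the dihydrofuran ring cis-selectively, with the chiral carboxylate ligands setting C2 as S by catalyst control (C3 is erased later).

Step 5
Reactants: 8 methyl (2S,3R)-4-chloro-6-methoxy-2-(4-methoxyphenyl)-2,3-dihydro-1-benzofuran-3-carboxylate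
Product: 9 (2S,3S)-4-chloro-6-methoxy-2-(4-methoxyphenyl)-2,3-dihydro-1-benzofuran-3-carboxylic acid (2,3-trans)
Conditions: LiOH, THF/MeOH/H2O, 40 °C; then aq. HCl
Reagents that add atoms: none
Why: Saponification under conditions that first equilibrate the ester α-center should give the more stable trans acid, C2 being untouched because ring opening of the enolate would be a reverse 5-endo-trig process.

**Fragment 2 (steps 6–12)**

Step 6
Reactants: 10 2-(2-hydroxy-3-methoxyphenyl)acetic acid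
Product: 11 methyl 2-(2-hydroxy-3-methoxyphenyl)acetate
Conditions: MeOH, H2SO4 (cat.), reflux
Reagents that add atoms: methanol, CO
Why: Fischer esterification in methanol should give the open methyl ester, since any lactone formed is re-opened by methanolysis.

Step 7
Reactants: 11 methyl 2-(2-hydroxy-3-methoxyphenyl)acetate; 4 4-methoxybenzyl chloride
Product: 12 methyl 2-{3-methoxy-2-[(4-methoxyphenyl)methoxy]phenyl}acetate
Conditions: K2CO3, Bu4NI (cat.), DMF, 50 °C
Reagents that add atoms: none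
Why: Williamson etherification of the phenol installs the future C2' with its 4-methoxyphenyl group.

Step 8
Reactants: 12 methyl 2-{3-methoxy-2-[(4-methoxyphenyl)methoxy]phenyl}acetate
Product: 13 methyl 2-diazo-2-{3-methoxy-2-[(4-methoxyphenyl)methoxy]phenyl}acetate
Conditions: 4-acetamidobenzenesulfonyl azide, DBU, MeCN, 0 °C to rt
Reagents that add atoms: 4-acetamidobenzenesulfonyl azide, CC(=O)Nc1ccc(cc1)S(=O)(=O)N=[N+]=[N-]
Why: Regitz diazo transfer to the arylacetate enolate is the standard entry to aryldiazoacetates.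

Step 9
Reactants: 13 methyl 2-diazo-2-{3-methoxy-2-[(4-methoxyphenyl)methoxy]phenyl}acetate
Product: 14 methyl (2R,3S)-7-methoxy-2-(4-methoxyphenyl)-2,3-dihydro-1-benzofuran-3-carboxylate (2,3-cis)
Conditions: Rh2(S-PTTL)4 (1 mol %), toluene, −60 °C
Reagents that add atoms: none
Why: The same intramolecular 1,5 C–H insertion as in step 4, here with the antipodal catalyst, should close ring system 2 cis-selectively and set C2' as R by catalyst control.

Step 10
Reactants: 14 methyl (2R,3S)-7-methoxy-2-(4-methoxyphenyl)-2,3-dihydro-1-benzofuran-3-carboxylate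
Product: 15 (2R,3R)-7-methoxy-2-(4-methoxyphenyl)-2,3-dihydro-1-benzofuran-3-carboxylic acid (2,3-trans)
Conditions: LiOH, THF/MeOH/H2O, 40 °C; then aq. HCl
Reagents that add atoms: none
Why: Epimerising saponification as in step 5 should give the trans acid with C2' unchanged.

Step 11
Reactants: 15 (2R,3R)-7-methoxy-2-(4-methoxyphenyl)-2,3-dihydro-1-benzofuran-3-carboxylic acid; 16 (3,5-dimethoxyphenyl)magnesium bromide
Product: 19 (2R,3R)-3-(3,5-dimethoxyphenyl)-7-methoxy-2-(4-methoxyphenyl)-2,3-dihydro-1-benzofuran, via N-acyloxyphthalimide 17 (not isolated), via arylzinc chloride 18 (not isolated)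
Conditions: 15: N-hydroxyphthalimide, DIC, DMAP (cat.), CH2Cl2, rt; 16: ZnCl2, THF, 0 °C; then NiCl2·glyme (20 mol %), 4,4'-di-tert-butyl-2,2'-bipyridine (40 mol %), THF/DMF, rt
Reagents that add atoms: none
Why: Nickel-catalysed decarboxylative Negishi arylation of the redox-active ester should deliver the aryl group to the planar C3' benzylic radical anti to the C2' aryl group, setting C3' as R (trans) by substrate control.

Step 12
Reactants: 19 (2R,3R)-3-(3,5-dimethoxyphenyl)-7-methoxy-2-(4-methoxyphenyl)-2,3-dihydro-1-benzofuran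
Product: 21 (2R,3R)-3-(3,5-dimethoxyphenyl)-5-iodo-7-methoxy-2-(4-methoxyphenyl)-2,3-dihydro-1-benzofuran, via arylboronate 20 (not isolated)
Conditions: [Ir(cod)(OMe)]2 (1.5 mol %), 4,4'-di-tert-butyl-2,2'-bipyridine, B2pin2, THF, 80 °C; then CuI (10 mol %), 1,10-phenanthroline, KI, MeOH/H2O, air, 80 °C
Reagents that add atoms: potassium iodide, [K+].[I-]
Why: Iridium-catalysed C–H borylation is sterically controlled and C5' is the only aromatic C–H of 19 with two hydrogen neighbours, and the copper-catalysed iododeboronation then replaces boron at the same carbon without electrophilic attack on the electron-rich dimethoxyphenyl ring.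

**Alkenylboronate (step 13)**

Step 13
Reactants: 22 tert-butyl(4-ethynylphenoxy)dimethylsilane
Product: 23 tert-butyldimethyl{4-[(Z)-2-(4,4,5,5-tetramethyl-1,3,2-dioxaborolan-2-yl)ethenyl]phenoxy}silane
Conditions: pinacolborane, [Rh(cod)Cl]2 (1.5 mol %), P(iPr)3, Et3N, cyclohexane, rt
Reagents that add atoms: pinacolborane, CC1(C)OBOC1(C)C
Why: Rhodium-catalysed anti-Markovnikov trans-hydroboration of a terminal alkyne proceeds through a rhodium vinylidene, so boron and the aryl group should end up cis (Z-alkenylboronate).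

**Union and endgame (steps 14–16)**

Step 14
Reactants: 9 (2S,3S)-4-chloro-6-methoxy-2-(4-methoxyphenyl)-2,3-dihydro-1-benzofuran-3-carboxylic acid; 21 (2R,3R)-3-(3,5-dimethoxyphenyl)-5-iodo-7-methoxy-2-(4-methoxyphenyl)-2,3-dihydro-1-benzofuran
Product: 27 (2S,3S)-4-chloro-3-[(2R,3R)-3-(3,5-dimethoxyphenyl)-7-methoxy-2-(4-methoxyphenyl)-2,3-dihydro-1-benzofuran-5-yl]-6-methoxy-2-(4-methoxyphenyl)-2,3-dihydro-1-benzofuran, via N-acyloxyphthalimide 24 (not isolated), via aryllithium 25 (not isolated), via arylzinc chloride 26 (not isolated)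
Conditions: 9: N-hydroxyphthalimide, DIC, CH2Cl2, rt, then DMF; 21: t-BuLi (2 equiv), THF, −78 °C, then ZnCl2, to rt; combined with NiCl2·glyme (20 mol %), 4,4'-di-tert-butyl-2,2'-bipyridine (40 mol %), THF/DMF, rt
Reagents that add atoms: none
Why: The arylnickel species formed from 26 and monovalent nickel reduces ester 24 by single-electron transfer; loss of phthalimide anion and CO2 leaves the C3 benzylic radical, which recombines with arylnickel to a trivalent nickel alkyl aryl that reductively eliminates the C3–C5' bond. The closest known reaction type is the nickel-catalysed decarboxylative Negishi arylation of secondary redox-active esters with arylzinc reagents. No ring is closed. The new center C3 is set by the substrate: the radical is planar and the 4-methoxyphenyl group on C2 blocks one face, so nickel and then the aryl group arrive anti to it, giving 3S (2,3-trans) from the fixed 2S center whatever the C3 configuration of 9. The step needs chemoselectivity for the ester over the C4 aryl chloride (electron transfer to the ester is fast at room temperature, oxidative addition into the hindered C–Cl bond is slow) and capture of the radical before ring opening (the C2–O bond lies near the nodal plane of the radical orbital, so β-scission is a reverse 5-endo-trig process). The aryl partner is unhindered because C5' has two ortho hydrogens, and t-BuLi is used so that no alkyl iodide remains to compete.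

Step 15
Reactants: 27 (2S,3S)-4-chloro-3-[(2R,3R)-3-(3,5-dimethoxyphenyl)-7-methoxy-2-(4-methoxyphenyl)-2,3-dihydro-1-benzofuran-5-yl]-6-methoxy-2-(4-methoxyphenyl)-2,3-dihydro-1-benzofuran
Product: 28 (2S,3S)-4-chloro-3-[(2R,3R)-3-(3,5-dihydroxyphenyl)-7-hydroxy-2-(4-hydroxyphenyl)-2,3-dihydro-1-benzofuran-5-yl]-2-(4-hydroxyphenyl)-2,3-dihydro-1-benzofuran-6-ol
Conditions: BBr3 (excess), CH2Cl2, −78 °C to rt; then MeOH, H2O
Reagents that add atoms: none
Why: BBr3 should cleave the six aryl methyl ethers (O-coordination, bromide attack at methyl) with the aryl chloride inert and no alkene yet present, and any reversible ionisation of the benzylic C2–O bonds re-closes to the trans rings anchored by the fixed C3 and C3' centers.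

Step 16
Reactants: 28 (2S,3S)-4-chloro-3-[(2R,3R)-3-(3,5-dihydroxyphenyl)-7-hydroxy-2-(4-hydroxyphenyl)-2,3-dihydro-1-benzofuran-5-yl]-2-(4-hydroxyphenyl)-2,3-dihydro-1-benzofuran-6-ol; 23 tert-butyldimethyl{4-[(Z)-2-(4,4,5,5-tetramethyl-1,3,2-dioxaborolan-2-yl)ethenyl]phenoxy}silane
Product: 30 4-[(Z)-2-{(2S,3S)-3-[(2R,3R)-3-(3,5-dihydroxyphenyl)-7-hydroxy-2-(4-hydroxyphenyl)-2,3-dihydro-1-benzofuran-5-yl]-6-hydroxy-2-(4-hydroxyphenyl)-2,3-dihydro-1-benzofuran-4-yl}ethenyl]phenol (CNP0172909.2), via silyl ether 29 (not isolated)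
Conditions: Pd(OAc)2 (5 mol %), SPhos, CsF, 1,4-dioxane/H2O, 70 °C, argon, exclusion of light
Reagents that add atoms: none
Why: Suzuki–Miyaura coupling of the aryl chloride (SPhos-ligated zerovalent palladium tolerates free phenols and hindered chlorides) with the Z-alkenylboronate proceeds with retention of alkene geometry, and fluoride, which activates boron, should also remove the silyl ether in the same flask.

**Compound list**

1 | 1-chloro-3,5-dimethoxybenzene | COc1cc(Cl)cc(OC)c1 | starting material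
2 | methyl 2-(2-chloro-4,6-dimethoxyphenyl)-2-oxoacetate | COC(=O)C(=O)c1c(Cl)cc(OC)cc1OC | intermediate
3 | methyl 2-(2-chloro-6-hydroxy-4-methoxyphenyl)-2-oxoacetate | COC(=O)C(=O)c1c(Cl)cc(OC)cc1O | intermediate
4 | 4-methoxybenzyl chloride | COc1ccc(CCl)cc1 | starting material
5 | methyl 2-{2-chloro-4-methoxy-6-[(4-methoxyphenyl)methoxy]phenyl}-2-oxoacetate | COC(=O)C(=O)c1c(Cl)cc(OC)cc1OCc1ccc(OC)cc1 | intermediate
6 | methyl 2-{2-chloro-4-methoxy-6-[(4-methoxyphenyl)methoxy]phenyl}-2-[2-(4-methylbenzenesulfonyl)hydrazinylidene]acetate | COC(=O)C(=NNS(=O)(=O)c1ccc(C)cc1)c1c(Cl)cc(OC)cc1OCc1ccc(OC)cc1 | intermediate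
7 | methyl 2-{2-chloro-4-methoxy-6-[(4-methoxyphenyl)methoxy]phenyl}-2-diazoacetate | COC(=O)C(=[N+]=[N-])c1c(Cl)cc(OC)cc1OCc1ccc(OC)cc1 | intermediate
8 | methyl (2S,3R)-4-chloro-6-methoxy-2-(4-methoxyphenyl)-2,3-dihydro-1-benzofuran-3-carboxylate (cis) | Clc1cc(OC)cc2c1[C@@H](C(=O)OC)[C@@H](c1ccc(OC)cc1)O2 | intermediate
9 | (2S,3S)-4-chloro-6-methoxy-2-(4-methoxyphenyl)-2,3-dihydro-1-benzofuran-3-carboxylic acid (trans) | Clc1cc(OC)cc2c1[C@H](C(=O)O)[C@@H](c1ccc(OC)cc1)O2 | intermediate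
10 | 2-(2-hydroxy-3-methoxyphenyl)acetic acid | COc1cccc(CC(=O)O)c1O | starting material
11 | methyl 2-(2-hydroxy-3-methoxyphenyl)acetate | COC(=O)Cc1cccc(OC)c1O | intermediate
12 | methyl 2-{3-methoxy-2-[(4-methoxyphenyl)methoxy]phenyl}acetate | COC(=O)Cc1cccc(OC)c1OCc1ccc(OC)cc1 | intermediate
13 | methyl 2-diazo-2-{3-methoxy-2-[(4-methoxyphenyl)methoxy]phenyl}acetate | COC(=O)C(=[N+]=[N-])c1cccc(OC)c1OCc1ccc(OC)cc1 | intermediate
14 | methyl (2R,3S)-7-methoxy-2-(4-methoxyphenyl)-2,3-dihydro-1-benzofuran-3-carboxylate (cis) | c1cc(OC)c2c(c1)[C@H](C(=O)OC)[C@H](c1ccc(OC)cc1)O2 | intermediate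
15 | (2R,3R)-7-methoxy-2-(4-methoxyphenyl)-2,3-dihydro-1-benzofuran-3-carboxylic acid (trans) | c1cc(OC)c2c(c1)[C@@H](C(=O)O)[C@H](c1ccc(OC)cc1)O2 | intermediate
16 | (3,5-dimethoxyphenyl)magnesium bromide | COc1cc(OC)cc([Mg]Br)c1 | starting material
17 | 1,3-dioxoisoindolin-2-yl (2R,3R)-7-methoxy-2-(4-methoxyphenyl)-2,3-dihydro-1-benzofuran-3-carboxylate | c1cc(OC)c2c(c1)[C@@H](C(=O)ON1C(=O)c3ccccc3C1=O)[C@H](c1ccc(OC)cc1)O2 | intermediate
18 | (3,5-dimethoxyphenyl)zinc chloride | COc1cc(OC)cc([Zn]Cl)c1 | intermediate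
19 | (2R,3R)-3-(3,5-dimethoxyphenyl)-7-methoxy-2-(4-methoxyphenyl)-2,3-dihydro-1-benzofuran | c1cc(OC)c2c(c1)[C@@H](c1cc(OC)cc(OC)c1)[C@H](c1ccc(OC)cc1)O2 | intermediate
20 | 2-[(2R,3R)-3-(3,5-dimethoxyphenyl)-7-methoxy-2-(4-methoxyphenyl)-2,3-dihydro-1-benzofuran-5-yl]-4,4,5,5-tetramethyl-1,3,2-dioxaborolane | CC1(C)OB(OC1(C)C)c1cc(OC)c2c(c1)[C@@H](c1cc(OC)cc(OC)c1)[C@H](c1ccc(OC)cc1)O2 | intermediate
21 | (2R,3R)-3-(3,5-dimethoxyphenyl)-5-iodo-7-methoxy-2-(4-methoxyphenyl)-2,3-dihydro-1-benzofuran | Ic1cc(OC)c2c(c1)[C@@H](c1cc(OC)cc(OC)c1)[C@H](c1ccc(OC)cc1)O2 | intermediate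
22 | tert-butyl(4-ethynylphenoxy)dimethylsilane | C#Cc1ccc(O[Si](C)(C)C(C)(C)C)cc1 | starting material
23 | tert-butyldimethyl{4-[(Z)-2-(4,4,5,5-tetramethyl-1,3,2-dioxaborolan-2-yl)ethenyl]phenoxy}silane | CC(C)(C)[Si](C)(C)Oc1ccc(/C=C\B2OC(C)(C)C(C)(C)O2)cc1 | intermediate
24 | 1,3-dioxoisoindolin-2-yl (2S,3S)-4-chloro-6-methoxy-2-(4-methoxyphenyl)-2,3-dihydro-1-benzofuran-3-carboxylate | Clc1cc(OC)cc2c1[C@H](C(=O)ON1C(=O)c3ccccc3C1=O)[C@@H](c1ccc(OC)cc1)O2 | intermediate
25 | [(2R,3R)-3-(3,5-dimethoxyphenyl)-7-methoxy-2-(4-methoxyphenyl)-2,3-dihydro-1-benzofuran-5-yl]lithium | [Li]c1cc(OC)c2c(c1)[C@@H](c1cc(OC)cc(OC)c1)[C@H](c1ccc(OC)cc1)O2 | intermediate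
26 | [(2R,3R)-3-(3,5-dimethoxyphenyl)-7-methoxy-2-(4-methoxyphenyl)-2,3-dihydro-1-benzofuran-5-yl]zinc chloride | Cl[Zn]c1cc(OC)c2c(c1)[C@@H](c1cc(OC)cc(OC)c1)[C@H](c1ccc(OC)cc1)O2 | intermediate
27 | (2S,3S)-4-chloro-3-[(2R,3R)-3-(3,5-dimethoxyphenyl)-7-methoxy-2-(4-methoxyphenyl)-2,3-dihydro-1-benzofuran-5-yl]-6-methoxy-2-(4-methoxyphenyl)-2,3-dihydro-1-benzofuran | Clc1cc(OC)cc2c1[C@H](c1cc(OC)c3c(c1)[C@@H](c1cc(OC)cc(OC)c1)[C@H](c1ccc(OC)cc1)O3)[C@@H](c1ccc(OC)cc1)O2 | intermediate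
28 | (2S,3S)-4-chloro-3-[(2R,3R)-3-(3,5-dihydroxyphenyl)-7-hydroxy-2-(4-hydroxyphenyl)-2,3-dihydro-1-benzofuran-5-yl]-2-(4-hydroxyphenyl)-2,3-dihydro-1-benzofuran-6-ol | Clc1cc(O)cc2c1[C@H](c1cc(O)c3c(c1)[C@@H](c1cc(O)cc(O)c1)[C@H](c1ccc(O)cc1)O3)[C@@H](c1ccc(O)cc1)O2 | intermediate
29 | (2S,3S)-4-[(Z)-2-{4-[(tert-butyldimethylsilyl)oxy]phenyl}ethenyl]-3-[(2R,3R)-3-(3,5-dihydroxyphenyl)-7-hydroxy-2-(4-hydroxyphenyl)-2,3-dihydro-1-benzofuran-5-yl]-2-(4-hydroxyphenyl)-2,3-dihydro-1-benzofuran-6-ol | CC(C)(C)[Si](C)(C)Oc1ccc(/C=C\c2cc(O)cc3c2[C@H](c2cc(O)c4c(c2)[C@@H](c2cc(O)cc(O)c2)[C@H](c2ccc(O)cc2)O4)[C@@H](c2ccc(O)cc2)O3)cc1 | intermediate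
30 | 4-[(Z)-2-{(2S,3S)-3-[(2R,3R)-3-(3,5-dihydroxyphenyl)-7-hydroxy-2-(4-hydroxyphenyl)-2,3-dihydro-1-benzofuran-5-yl]-6-hydroxy-2-(4-hydroxyphenyl)-2,3-dihydro-1-benzofuran-4-yl}ethenyl]phenol (CNP0172909.2) | Oc1ccc(/C=C\c2cc(O)cc3c2[C@H](c2cc(O)c4c(c2)[C@@H](c2cc(O)cc(O)c2)[C@H](c2ccc(O)cc2)O4)[C@@H](c2ccc(O)cc2)O3)cc1 | target

**Count**

Total step count: 16. Longest linear sequence: 10 steps (steps 6–12, then 14, 15 and 16).

**Steps most likely to fail, with fallbacks**

Step 14 (fragment union). What may go wrong: capture of the hindered C3 radical by arylnickel is slower than its reduction or dimerisation; the catalyst is diverted by oxidative addition into the C4–Cl bond; or the aryl group is delivered without a clear preference for the face anti to the C2 aryl group. The fallback makes the same bond by carbonyl addition and closes ring system 1 afterwards by a donor/donor carbene C–H insertion. It sets out from 1, 4 and the aryllithium 25 (made from 21 as in step 14) and comes back at 27. Vilsmeier–Haack formylation of 1 (POCl3, DMF) should give 2-chloro-4,6-dimethoxybenzaldehyde F1. Chelation-controlled demethylation with BCl3 should give 2-chloro-6-hydroxy-4-methoxybenzaldehyde F2, and alkylation with 4 (K2CO3, DMF) the 4-methoxybenzyl ether aldehyde F3. Addition of 25 at −78 °C should give the diarylmethanol F4 (both carbinol epimers), and Dess–Martin oxidation the diaryl ketone F5. Hydrazine hydrate should give the hydrazone F6 and MnO2 the diaryldiazomethane F7. With Rh2(PTAD)4 (whichever enantiomer sets 3S) F7 should insert into the benzylic ether C–H bond to give the 2,3-cis dihydrobenzofuran F8. A Lewis acid (BF3·OEt2, CH2Cl2) then epimerises C2 through reversible ionisation of the benzylic C–O bond to the more stable trans isomer, which is 27.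

Step 15 (global demethylation). What may go wrong: while BBr3 is bound to the ring oxygens, the benzylic C2–O bond of ring system 1 ionises and the cation loses the C3 proton or alkylates a neighbouring electron-rich ring, so the ring does not re-close. The fallback moves the demethylation to the two fragments and carries fluoride-labile silyl ethers through the union. It sets out from 21 and 9 and comes back at 28. BBr3 on 21 should give the tetraphenol iodide F9, and TBSCl/imidazole its tetrakis(silyl ether) F10. BBr3 on 9 should give the dihydroxy acid F11, TBSCl/imidazole the fully silylated silyl ester F12, and brief aqueous K2CO3 in THF/MeOH the bis(silyl ether) acid F13. The union as in step 14 (in situ N-acyloxyphthalimide F14, aryllithium F15, arylzinc chloride F16) should give the hexakis(silyl ether) F17, and Bu4NF buffered with AcOH returns 28.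

Step 16 (cis-styryl group). What may go wrong: slow oxidative addition into the hindered aryl chloride in the presence of six phenoxides lets protodeboronation and Z to E isomerisation of the alkenylboron partner compete. The fallback couples an alkyne and then adds hydrogen to one face. It sets out from 28 and 22 and comes back at 30. Copper-free Sonogashira coupling (PdCl2(MeCN)2, XPhos, Cs2CO3, MeCN, 80 °C) should give the silylated diarylalkyne F18, desilylated in the same flask with Bu4NF to the heptaphenol alkyne F19. Semi-hydrogenation over lead-poisoned Pd on CaCO3 (Lindlar catalyst) with quinoline and H2 (1 atm) delivers both hydrogens to one face of the alkyne and should give the Z alkene 30.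

**Further compounds**

F1 | step 14 | 2-chloro-4,6-dimethoxybenzaldehyde | COc1cc(Cl)c(C=O)c(OC)c1
F2 | step 14 | 2-chloro-6-hydroxy-4-methoxybenzaldehyde | COc1cc(O)c(C=O)c(Cl)c1
F3 | step 14 | 2-chloro-4-methoxy-6-[(4-methoxyphenyl)methoxy]benzaldehyde | COc1ccc(COc2cc(OC)cc(Cl)c2C=O)cc1
F4 | step 14 | {2-chloro-4-methoxy-6-[(4-methoxyphenyl)methoxy]phenyl}[(2R,3R)-3-(3,5-dimethoxyphenyl)-7-methoxy-2-(4-methoxyphenyl)-2,3-dihydro-1-benzofuran-5-yl]methanol | COc1ccc(COc2cc(OC)cc(Cl)c2C(O)c2cc(OC)c3c(c2)[C@@H](c2cc(OC)cc(OC)c2)[C@H](c2ccc(OC)cc2)O3)cc1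
F5 | step 14 | {2-chloro-4-methoxy-6-[(4-methoxyphenyl)methoxy]phenyl}[(2R,3R)-3-(3,5-dimethoxyphenyl)-7-methoxy-2-(4-methoxyphenyl)-2,3-dihydro-1-benzofuran-5-yl]methanone | COc1ccc(COc2cc(OC)cc(Cl)c2C(=O)c2cc(OC)c3c(c2)[C@@H](c2cc(OC)cc(OC)c2)[C@H](c2ccc(OC)cc2)O3)cc1
F6 | step 14 | hydrazone of ketone F5 | COc1ccc(COc2cc(OC)cc(Cl)c2C(=NN)c2cc(OC)c3c(c2)[C@@H](c2cc(OC)cc(OC)c2)[C@H](c2ccc(OC)cc2)O3)cc1
F7 | step 14 | diaryldiazomethane from F6 | COc1ccc(COc2cc(OC)cc(Cl)c2C(=[N+]=[N-])c2cc(OC)c3c(c2)[C@@H](c2cc(OC)cc(OC)c2)[C@H](c2ccc(OC)cc2)O3)cc1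
F8 | step 14 | (2R,3S)-4-chloro-3-[(2R,3R)-3-(3,5-dimethoxyphenyl)-7-methoxy-2-(4-methoxyphenyl)-2,3-dihydro-1-benzofuran-5-yl]-6-methoxy-2-(4-methoxyphenyl)-2,3-dihydro-1-benzofuran (2,3-cis) | Clc1cc(OC)cc2c1[C@H](c1cc(OC)c3c(c1)[C@@H](c1cc(OC)cc(OC)c1)[C@H](c1ccc(OC)cc1)O3)[C@H](c1ccc(OC)cc1)O2
F9 | step 15 | (2R,3R)-3-(3,5-dihydroxyphenyl)-2-(4-hydroxyphenyl)-5-iodo-2,3-dihydro-1-benzofuran-7-ol | Ic1cc(O)c2c(c1)[C@@H](c1cc(O)cc(O)c1)[C@H](c1ccc(O)cc1)O2
F10 | step 15 | tetrakis(tert-butyldimethylsilyl) ether of F9 | Ic1cc(O[Si](C)(C)C(C)(C)C)c2c(c1)[C@@H](c1cc(O[Si](C)(C)C(C)(C)C)cc(O[Si](C)(C)C(C)(C)C)c1)[C@H](c1ccc(O[Si](C)(C)C(C)(C)C)cc1)O2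
F11 | step 15 | (2S,3S)-4-chloro-6-hydroxy-2-(4-hydroxyphenyl)-2,3-dihydro-1-benzofuran-3-carboxylic acid | Clc1cc(O)cc2c1[C@H](C(=O)O)[C@@H](c1ccc(O)cc1)O2
F12 | step 15 | tert-butyldimethylsilyl (2S,3S)-6-[(tert-butyldimethylsilyl)oxy]-2-{4-[(tert-butyldimethylsilyl)oxy]phenyl}-4-chloro-2,3-dihydro-1-benzofuran-3-carboxylate | Clc1cc(O[Si](C)(C)C(C)(C)C)cc2c1[C@H](C(=O)O[Si](C)(C)C(C)(C)C)[C@@H](c1ccc(O[Si](C)(C)C(C)(C)C)cc1)O2
F13 | step 15 | (2S,3S)-6-[(tert-butyldimethylsilyl)oxy]-2-{4-[(tert-butyldimethylsilyl)oxy]phenyl}-4-chloro-2,3-dihydro-1-benzofuran-3-carboxylic acid | Clc1cc(O[Si](C)(C)C(C)(C)C)cc2c1[C@H](C(=O)O)[C@@H](c1ccc(O[Si](C)(C)C(C)(C)C)cc1)O2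
F14 | step 15 | 1,3-dioxoisoindolin-2-yl ester of F13 | Clc1cc(O[Si](C)(C)C(C)(C)C)cc2c1[C@H](C(=O)ON1C(=O)c3ccccc3C1=O)[C@@H](c1ccc(O[Si](C)(C)C(C)(C)C)cc1)O2
F15 | step 15 | aryllithium from F10 | [Li]c1cc(O[Si](C)(C)C(C)(C)C)c2c(c1)[C@@H](c1cc(O[Si](C)(C)C(C)(C)C)cc(O[Si](C)(C)C(C)(C)C)c1)[C@H](c1ccc(O[Si](C)(C)C(C)(C)C)cc1)O2
F16 | step 15 | arylzinc chloride from F15 | Cl[Zn]c1cc(O[Si](C)(C)C(C)(C)C)c2c(c1)[C@@H](c1cc(O[Si](C)(C)C(C)(C)C)cc(O[Si](C)(C)C(C)(C)C)c1)[C@H](c1ccc(O[Si](C)(C)C(C)(C)C)cc1)O2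
F17 | step 15 | hexakis(tert-butyldimethylsilyl) ether of 28 | Clc1cc(O[Si](C)(C)C(C)(C)C)cc2c1[C@H](c1cc(O[Si](C)(C)C(C)(C)C)c3c(c1)[C@@H](c1cc(O[Si](C)(C)C(C)(C)C)cc(O[Si](C)(C)C(C)(C)C)c1)[C@H](c1ccc(O[Si](C)(C)C(C)(C)C)cc1)O3)[C@@H](c1ccc(O[Si](C)(C)C(C)(C)C)cc1)O2
F18 | step 16 | (2S,3S)-4-({4-[(tert-butyldimethylsilyl)oxy]phenyl}ethynyl)-3-[(2R,3R)-3-(3,5-dihydroxyphenyl)-7-hydroxy-2-(4-hydroxyphenyl)-2,3-dihydro-1-benzofuran-5-yl]-2-(4-hydroxyphenyl)-2,3-dihydro-1-benzofuran-6-ol | CC(C)(C)[Si](C)(C)Oc1ccc(C#Cc2cc(O)cc3c2[C@H](c2cc(O)c4c(c2)[C@@H](c2cc(O)cc(O)c2)[C@H](c2ccc(O)cc2)O4)[C@@H](c2ccc(O)cc2)O3)cc1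
F19 | step 16 | (2S,3S)-3-[(2R,3R)-3-(3,5-dihydroxyphenyl)-7-hydroxy-2-(4-hydroxyphenyl)-2,3-dihydro-1-benzofuran-5-yl]-2-(4-hydroxyphenyl)-4-[(4-hydroxyphenyl)ethynyl]-2,3-dihydro-1-benzofuran-6-ol | Oc1ccc(C#Cc2cc(O)cc3c2[C@H](c2cc(O)c4c(c2)[C@@H](c2cc(O)cc(O)c2)[C@H](c2ccc(O)cc2)O4)[C@@H](c2ccc(O)cc2)O3)cc1
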